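**Retrosynthetic overview** (oxane locants: O1, C2 aryl-bearing, C3, C4 carbonyl, C5, C6; C1' is the side-chain carbinol carbon)
1. Target 19 ⇐ tribenzyl ketone 18 (hydrogenolysis) ⇐ oxan-4-ol 17 (oxidation at C4).
2. The oxane is the only ring formed (the arenes are bought). It is closed last, at C3–C4, by Lewis-acid attack of enol-ether carbon C3 on aldehyde carbon C4 with in situ silane reduction at C2 (15 → 17).
3. Enabling feature: O1–C2(aryl)–C3–C4(=O) of the oxane is a β-alkoxy ketone (aldol) array whose C2 is both benzylic to the electron-rich guaiacyl ring and bound to ring oxygen O1. C2=C3 can therefore be carried as a nucleophilic 1-arylvinyl ether, and C2 can pass through an aryl-stabilised oxocarbenium ion that is reduced to the 2,6-cis oxane.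
4. Aldehyde 15 ⇐ aryl ester 12 (methylenation supplies C3) ⇐ alcohol 10 + acid 11.
5. Alcohol 10 ⇐ aldehyde 5 by reagent-controlled anti allylation (C6 stereocentre) and ozonolysis (C4); 5 ⇐ (S)-4-hydroxyphenyllactic acid 1 (C1' stereocentre from the chiral pool).

Key step: step 11

Assumption: (S)-4-hydroxyphenyllactic acid (the diazotisation product of L-tyrosine) and (+)-Ipc2B(allyl) solution are taken as purchasable.

**Step 1**
Reactants: 1 (2S)-2-hydroxy-3-(4-hydroxyphenyl)propanoic acid
Product: 2 benzyl (2S)-3-[4-(benzyloxy)phenyl]-2-hydroxypropanoate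
Conditions: BnBr (2.2 equiv), K2CO3, DMF, rt
Reagents that add atoms: benzyl bromide, BrCc1ccccc1
Why: Williamson and carboxylate alkylation, in which carbonate deprotonates only the phenol and the acid, so both should be benzylated while the secondary alcohol and the stereocentre stay untouched.

**Step 2**
Reactants: 2 benzyl (2S)-3-[4-(benzyloxy)phenyl]-2-hydroxypropanoate
Product: 3 benzyl (2S)-2-(benzyloxy)-3-[4-(benzyloxy)phenyl]propanoate
Conditions: benzyl 2,2,2-trichloroacetimidate, TfOH (cat.), CH2Cl2–cyclohexane, 0 °C → rt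
Reagents that add atoms: benzyl 2,2,2-trichloroacetimidate, N=C(OCc1ccccc1)C(Cl)(Cl)Cl
Why: Acid-catalysed imidate O-benzylation runs without base, so the α-alkoxy ester stereocentre should not epimerise.

**Step 3**
Reactants: 3 benzyl (2S)-2-(benzyloxy)-3-[4-(benzyloxy)phenyl]propanoate
Product: 5 (2S)-2-(benzyloxy)-3-[4-(benzyloxy)phenyl]propanal, via aluminium hemiacetal 4 (not isolated)
Conditions: iBu2AlH (1.1 equiv), CH2Cl2, −78 °C; then MeOH, aq. potassium sodium tartrate
Reagents that add atoms: none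
Why: Partial ester reduction with iBu2AlH, in which the α-alkoxy-chelated aluminium hemiacetal 4 should persist at −78 °C and release the aldehyde only on work-up, so over-reduction is avoided and the crude aldehyde can be used at once before it epimerises.

**Step 4**
Reactants: 5 (2S)-2-(benzyloxy)-3-[4-(benzyloxy)phenyl]propanal
Product: 7 (2S,3R)-2-(benzyloxy)-1-[4-(benzyloxy)phenyl]hex-5-en-3-ol, via homoallyl borinate 6 (not isolated)
Conditions: (+)-Ipc2B(allyl) (the reagent derived from (−)-α-pinene), Et2O, −78 °C; then NaOH, 30% H2O2, 0 °C → rt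
Reagents that add atoms: (+)-B-allyldiisopinocampheylborane, C=CCB([C@H]1C[C@H]2C[C@@H]([C@@H]1C)C2(C)C)[C@H]1C[C@H]2C[C@@H]([C@@H]1C)C2(C)C
Why: Brown allylboration through a chair Zimmerman–Traxler transition state, in which this enantiomer of the reagent should add to the aldehyde face that the Felkin–Anh (non-chelate) preference of the α-benzyloxy aldehyde also favours, setting the new carbinol centre (3R) anti to the existing (2S) centre.

**Step 5**
Reactants: 7 (2S,3R)-2-(benzyloxy)-1-[4-(benzyloxy)phenyl]hex-5-en-3-ol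
Product: 9 (3R,4S)-4-(benzyloxy)-5-[4-(benzyloxy)phenyl]pentane-1,3-diol, via ozonide 8 (not isolated)
Conditions: O3, CH2Cl2, −78 °C (Sudan Red 7B end-point); then NaBH4, MeOH, −78 → 0 °C
Reagents that add atoms: ozone, [O-][O+]=O
Why: Ozonolysis with reductive work-up, in which the terminal alkene should react far faster than the benzyl ethers and arenes and NaBH4 reduces the ozonide directly to the 1,3-diol without touching either stereocentre.

**Step 6**
Reactants: 9 (3R,4S)-4-(benzyloxy)-5-[4-(benzyloxy)phenyl]pentane-1,3-diol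
Product: 10 (3R,4S)-4-(benzyloxy)-5-[4-(benzyloxy)phenyl]-1-[(tert-butyldimethylsilyl)oxy]pentan-3-ol
Conditions: TBSCl (1.05 equiv), imidazole, CH2Cl2, 0 °C
Reagents that add atoms: tert-butyldimethylsilyl chloride, CC(C)(C)[Si](C)(C)Cl
Why: Silylation should be selective for the unhindered primary hydroxyl over the secondary hydroxyl that is flanked by the benzyloxy-bearing carbon.

**Step 7**
Reactants: 10 (3R,4S)-4-(benzyloxy)-5-[4-(benzyloxy)phenyl]-1-[(tert-butyldimethylsilyl)oxy]pentan-3-ol; 11 4-(benzyloxy)-3-methoxybenzoic acid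
Product: 12 (3R,4S)-4-(benzyloxy)-5-[4-(benzyloxy)phenyl]-1-[(tert-butyldimethylsilyl)oxy]pentan-3-yl 4-(benzyloxy)-3-methoxybenzoate
Conditions: EDC·HCl, DMAP, CH2Cl2, rt
Reagents that add atoms: none
Why: Steglich esterification, in which the acylpyridinium formed from 11 should acylate the secondary alcohol with retention because no bond to the stereocentre is broken.

**Step 8**
Reactants: 12 (3R,4S)-4-(benzyloxy)-5-[4-(benzyloxy)phenyl]-1-[(tert-butyldimethylsilyl)oxy]pentan-3-yl 4-(benzyloxy)-3-methoxybenzoate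
Product: 13 tert-butyl{[(3R,4S)-4-(benzyloxy)-5-[4-(benzyloxy)phenyl]-3-({1-[4-(benzyloxy)-3-methoxyphenyl]ethenyl}oxy)pentyl]oxy}dimethylsilane
Conditions: Cp2TiMe2 (3 equiv), toluene–THF, 70 °C, dark; filtration through basic alumina
Reagents that add atoms: dimethyltitanocene, C[Ti](C)(C1C=CC=C1)C1C=CC=C1
Why: Petasis methylenation, in which thermally generated Cp2Ti=CH2 adds to the ester carbonyl and cycloreverts to the 1-arylvinyl ether under non-acidic conditions that silyl and benzyl ethers tolerate.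

**Step 9**
Reactants: 13 tert-butyl{[(3R,4S)-4-(benzyloxy)-5-[4-(benzyloxy)phenyl]-3-({1-[4-(benzyloxy)-3-methoxyphenyl]ethenyl}oxy)pentyl]oxy}dimethylsilane
Product: 14 (3R,4S)-4-(benzyloxy)-5-[4-(benzyloxy)phenyl]-3-({1-[4-(benzyloxy)-3-methoxyphenyl]ethenyl}oxy)pentan-1-ol
Conditions: Bu4NF, THF, 0 °C → rt
Reagents that add atoms: none
Why: Fluoride-mediated desilylation is basic, so the acid-labile enol ether should survive.

**Step 10**
Reactants: 14 (3R,4S)-4-(benzyloxy)-5-[4-(benzyloxy)phenyl]-3-({1-[4-(benzyloxy)-3-methoxyphenyl]ethenyl}oxy)pentan-1-ol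
Product: 15 (3R,4S)-4-(benzyloxy)-5-[4-(benzyloxy)phenyl]-3-({1-[4-(benzyloxy)-3-methoxyphenyl]ethenyl}oxy)pentanal
Conditions: Dess–Martin periodinane, pyridine, CH2Cl2, 0 °C; used crude
Reagents that add atoms: none
Why: Dess–Martin oxidation buffered with pyridine should give the aldehyde without free acid that would hydrolyse the enol ether and without strong base that would trigger β-elimination of the enolate-like vinyloxy group.

**Step 11**
Reactants: 15 (3R,4S)-4-(benzyloxy)-5-[4-(benzyloxy)phenyl]-3-({1-[4-(benzyloxy)-3-methoxyphenyl]ethenyl}oxy)pentanal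
Product: 17 (2S,6R)-2-[4-(benzyloxy)-3-methoxyphenyl]-6-{(1S)-1-(benzyloxy)-2-[4-(benzyloxy)phenyl]ethyl}oxan-4-ol as a mixture of C4 epimers, via cyclic oxocarbenium ion 16 (not isolated)
Conditions: BF3·OEt2 (1.5 equiv), Et3SiH (5 equiv), 2,6-di-tert-butyl-4-methylpyridine (0.3 equiv), CH2Cl2 (0.02 M), −78 → −40 °C; then aq. NaHCO3
Reagents that add atoms: none
Why: Proposed new method: BF3 activates the aldehyde carbonyl, the nucleophilic CH2 terminus of the 1-arylvinyl ether attacks it (vinyl-ether aldol addition, the opening event of a Mukaiyama aldol–Prins cascade) to forge the C3–C4 bond, and the resulting 2-aryl oxocarbenium ion 16, stabilised by the para-benzyloxy group, is reduced in situ by Et3SiH; the closest known reaction types are the Lewis-acid addition of alkyl enol ethers to aldehydes and the BF3·OEt2/Et3SiH reduction of cyclic aryl oxocarbenium ions used for C-aryl glycosides. The oxane ring closes in a 6-(enolendo)-exo-trig mode (enol ether C=C inside the new ring, aldehyde C=O outside it) through a chair in which the C6 side chain is equatorial. The new C2 stereocentre is set by stereoelectronically controlled axial hydride delivery to the half-chair oxocarbenium ion with the C6 substituent pseudo-equatorial, which should place the aryl group cis to the side chain (2S). The new C4 carbinol centre is uncontrolled and irrelevant, because both epimers, and any endocyclic enol ether that forms by proton loss and re-protonates, converge on one ketone in step 12. The step needs C-attack on the aldehyde to outrun protonation or reduction of the acyclic enol ether and silane reduction of the aldehyde; the six-membered intramolecular trajectory, the high nucleophilicity of the aryl-substituted enol ether, the hindered pyridine as proton scavenger and the low temperature should secure this, and the neighbouring benzyl ether cannot trap the cation irreversibly.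

**Step 12**
Reactants: 17 (2S,6R)-2-[4-(benzyloxy)-3-methoxyphenyl]-6-{(1S)-1-(benzyloxy)-2-[4-(benzyloxy)phenyl]ethyl}oxan-4-ol
Product: 18 (2S,6R)-2-[4-(benzyloxy)-3-methoxyphenyl]-6-{(1S)-1-(benzyloxy)-2-[4-(benzyloxy)phenyl]ethyl}oxan-4-one
Conditions: Dess–Martin periodinane, pyridine, CH2Cl2, rt
Reagents that add atoms: none
Why: Dess–Martin oxidation should convert both C4 epimers into the single ketone, and the diequatorial 2,6-cis arrangement is the thermodynamically preferred one, so C2 and C6 are not at risk.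

**Step 13**
Reactants: 18 (2S,6R)-2-[4-(benzyloxy)-3-methoxyphenyl]-6-{(1S)-1-(benzyloxy)-2-[4-(benzyloxy)phenyl]ethyl}oxan-4-one
Product: 19 (2S,6R)-2-(4-hydroxy-3-methoxyphenyl)-6-[(1S)-1-hydroxy-2-(4-hydroxyphenyl)ethyl]oxan-4-one
Conditions: H2 (1 atm), 10% Pd/C, EtOAc–EtOH, rt
Reagents that add atoms: none
Why: Catalytic hydrogenolysis should remove the two aryl benzyl ethers and the alkyl benzyl ether, while the ring C2–O1 bond, a hindered secondary benzylic dialkyl ether, is cleaved much more slowly and the ketone is not reduced.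

**Compound list**
1 | (2S)-2-hydroxy-3-(4-hydroxyphenyl)propanoic acid | OC(=O)[C@@H](O)Cc1ccc(O)cc1 | starting material
2 | benzyl (2S)-3-[4-(benzyloxy)phenyl]-2-hydroxypropanoate | O=C(OCc1ccccc1)[C@@H](O)Cc1ccc(OCc2ccccc2)cc1 | intermediate
3 | benzyl (2S)-2-(benzyloxy)-3-[4-(benzyloxy)phenyl]propanoate | O=C(OCc1ccccc1)[C@@H](OCc1ccccc1)Cc1ccc(OCc2ccccc2)cc1 | intermediate
4 | [(2S)-1,2-bis(benzyloxy)-3-[4-(benzyloxy)phenyl]propoxy]bis(2-methylpropyl)alumane (aluminium hemiacetal, not isolated) | CC(C)C[Al](CC(C)C)OC(OCc1ccccc1)[C@@H](OCc1ccccc1)Cc1ccc(OCc2ccccc2)cc1 | intermediate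
5 | (2S)-2-(benzyloxy)-3-[4-(benzyloxy)phenyl]propanal | O=C[C@@H](OCc1ccccc1)Cc1ccc(OCc2ccccc2)cc1 | intermediate
6 | (2S,3R)-2-(benzyloxy)-1-[4-(benzyloxy)phenyl]hex-5-en-3-yl diisopinocampheylborinate (not isolated) | C=CC[C@H]([C@@H](OCc1ccccc1)Cc1ccc(OCc2ccccc2)cc1)OB([C@H]1C[C@H]2C[C@@H]([C@@H]1C)C2(C)C)[C@H]1C[C@H]2C[C@@H]([C@@H]1C)C2(C)C | intermediate
7 | (2S,3R)-2-(benzyloxy)-1-[4-(benzyloxy)phenyl]hex-5-en-3-ol | C=CC[C@H]([C@@H](OCc1ccccc1)Cc1ccc(OCc2ccccc2)cc1)O | intermediate
8 | (2R,3S)-3-(benzyloxy)-4-[4-(benzyloxy)phenyl]-1-(1,2,4-trioxolan-3-yl)butan-2-ol (ozonide, not isolated) | C1OOC(C[C@H]([C@@H](OCc2ccccc2)Cc2ccc(OCc3ccccc3)cc2)O)O1 | intermediate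
9 | (3R,4S)-4-(benzyloxy)-5-[4-(benzyloxy)phenyl]pentane-1,3-diol | OCC[C@H]([C@@H](OCc1ccccc1)Cc1ccc(OCc2ccccc2)cc1)O | intermediate
10 | (3R,4S)-4-(benzyloxy)-5-[4-(benzyloxy)phenyl]-1-[(tert-butyldimethylsilyl)oxy]pentan-3-ol | CC(C)(C)[Si](C)(C)OCC[C@H]([C@@H](OCc1ccccc1)Cc1ccc(OCc2ccccc2)cc1)O | intermediate
11 | 4-(benzyloxy)-3-methoxybenzoic acid | COc1cc(C(=O)O)ccc1OCc1ccccc1 | starting material
12 | (3R,4S)-4-(benzyloxy)-5-[4-(benzyloxy)phenyl]-1-[(tert-butyldimethylsilyl)oxy]pentan-3-yl 4-(benzyloxy)-3-methoxybenzoate | CC(C)(C)[Si](C)(C)OCC[C@H]([C@@H](OCc1ccccc1)Cc1ccc(OCc2ccccc2)cc1)OC(=O)c1ccc(OCc2ccccc2)c(OC)c1 | intermediate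
13 | tert-butyl{[(3R,4S)-4-(benzyloxy)-5-[4-(benzyloxy)phenyl]-3-({1-[4-(benzyloxy)-3-methoxyphenyl]ethenyl}oxy)pentyl]oxy}dimethylsilane | CC(C)(C)[Si](C)(C)OCC[C@H]([C@@H](OCc1ccccc1)Cc1ccc(OCc2ccccc2)cc1)OC(=C)c1ccc(OCc2ccccc2)c(OC)c1 | intermediate
14 | (3R,4S)-4-(benzyloxy)-5-[4-(benzyloxy)phenyl]-3-({1-[4-(benzyloxy)-3-methoxyphenyl]ethenyl}oxy)pentan-1-ol | OCC[C@H]([C@@H](OCc1ccccc1)Cc1ccc(OCc2ccccc2)cc1)OC(=C)c1ccc(OCc2ccccc2)c(OC)c1 | intermediate
15 | (3R,4S)-4-(benzyloxy)-5-[4-(benzyloxy)phenyl]-3-({1-[4-(benzyloxy)-3-methoxyphenyl]ethenyl}oxy)pentanal | O=CC[C@H]([C@@H](OCc1ccccc1)Cc1ccc(OCc2ccccc2)cc1)OC(=C)c1ccc(OCc2ccccc2)c(OC)c1 | intermediate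
16 | (6R)-2-[4-(benzyloxy)-3-methoxyphenyl]-6-{(1S)-1-(benzyloxy)-2-[4-(benzyloxy)phenyl]ethyl}-4-[(trifluoroboranuidyl)oxy]-3,4,5,6-tetrahydropyrylium (zwitterion, not isolated) | COc1cc(C2=[O+][C@@H]([C@@H](OCc3ccccc3)Cc3ccc(OCc4ccccc4)cc3)CC(O[B-](F)(F)F)C2)ccc1OCc1ccccc1 | intermediate
17 | (2S,6R)-2-[4-(benzyloxy)-3-methoxyphenyl]-6-{(1S)-1-(benzyloxy)-2-[4-(benzyloxy)phenyl]ethyl}oxan-4-ol (mixture of C4 epimers) | COc1cc([C@@H]2CC(O)C[C@H]([C@@H](OCc3ccccc3)Cc3ccc(OCc4ccccc4)cc3)O2)ccc1OCc1ccccc1 | intermediate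
18 | (2S,6R)-2-[4-(benzyloxy)-3-methoxyphenyl]-6-{(1S)-1-(benzyloxy)-2-[4-(benzyloxy)phenyl]ethyl}oxan-4-one | COc1cc([C@@H]2CC(=O)C[C@H]([C@@H](OCc3ccccc3)Cc3ccc(OCc4ccccc4)cc3)O2)ccc1OCc1ccccc1 | intermediate
19 | (2S,6R)-2-(4-hydroxy-3-methoxyphenyl)-6-[(1S)-1-hydroxy-2-(4-hydroxyphenyl)ethyl]oxan-4-one | COc1cc([C@@H]2CC(=O)C[C@H]([C@@H](O)Cc3ccc(O)cc3)O2)ccc1O | target

Total step count: 13
Longest linear sequence: 13 steps (1 → 19); acid 11 enters at step 7.

**Steps most likely to fail**

Step 11 (proposed cyclisation–reduction). The acyclic enol ether may be protonated and reduced before it cyclises, the activated aldehyde may be reduced directly by the silane, or the oxocarbenium ion may lose a proton and then ionise at C4. The fallback uses known Prins chemistry; it sets out from homoallylic alcohol 7 and comes back to the route at ketone 18. Alcohol 7 and commercial 4-(benzyloxy)-3-methoxybenzaldehyde are treated with CF3CO2H in CH2Cl2 at 0 °C → rt. Prins cyclisation through a chair with both substituents equatorial and equatorial capture by trifluoroacetate should give the all-cis ester (2S,4S,6R)-2-[4-(benzyloxy)-3-methoxyphenyl]-6-{(1S)-1-(benzyloxy)-2-[4-(benzyloxy)phenyl]ethyl}oxan-4-yl trifluoroacetate F1. Methanolysis with K2CO3 in MeOH should give the all-cis alcohol (2S,4S,6R)-2-[4-(benzyloxy)-3-methoxyphenyl]-6-{(1S)-1-(benzyloxy)-2-[4-(benzyloxy)phenyl]ethyl}oxan-4-ol F2, and Dess–Martin oxidation as in step 12 should deliver 18.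

Step 8 (methylenation). Methylenation of the electron-rich, hindered benzoate may be sluggish, and the 1-arylvinyl ether may be lost by hydrolysis during isolation. The fallback builds the enol ether by ketal exchange and elimination instead of carbonyl olefination; it sets out from alcohol 10 and comes back at enol ether 13. Commercial 1-[4-(benzyloxy)-3-methoxyphenyl]ethanone is converted with HC(OMe)3 and catalytic TsOH in MeOH into the dimethyl ketal 1-(benzyloxy)-4-(1,1-dimethoxyethyl)-2-methoxybenzene F3. Exchange with alcohol 10 (PPTS, toluene, 5 Å molecular sieves) should give the mixed methyl ketal tert-butyl{[(3R,4S)-4-(benzyloxy)-5-[4-(benzyloxy)phenyl]-3-({1-[4-(benzyloxy)-3-methoxyphenyl]-1-methoxyethyl}oxy)pentyl]oxy}dimethylsilane F4. TMSOTf and iPr2NEt in CH2Cl2 at −20 °C should then remove the less hindered methoxy group as methoxytrimethylsilane and leave 13.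

Step 13 (global debenzylation). Hydrogenolysis may also cleave the ring benzylic C2–O1 bond once the phenol is free, or may stall at the secondary alkyl benzyl ether. The fallback replaces reductive cleavage by Lewis-acid dealkylation with a cation scavenger; it sets out from 18 and comes back at 19. Treatment with BCl3 and pentamethylbenzene in CH2Cl2 at −78 °C should cleave the three benzyl ethers without hydrogen and without a new intermediate (F0).

**Further compounds**
F1 | step 11 | (2S,4S,6R)-2-[4-(benzyloxy)-3-methoxyphenyl]-6-{(1S)-1-(benzyloxy)-2-[4-(benzyloxy)phenyl]ethyl}oxan-4-yl trifluoroacetate | COc1cc([C@@H]2C[C@H](OC(=O)C(F)(F)F)C[C@H]([C@@H](OCc3ccccc3)Cc3ccc(OCc4ccccc4)cc3)O2)ccc1OCc1ccccc1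
F2 | step 11 | (2S,4S,6R)-2-[4-(benzyloxy)-3-methoxyphenyl]-6-{(1S)-1-(benzyloxy)-2-[4-(benzyloxy)phenyl]ethyl}oxan-4-ol | COc1cc([C@@H]2C[C@H](O)C[C@H]([C@@H](OCc3ccccc3)Cc3ccc(OCc4ccccc4)cc3)O2)ccc1OCc1ccccc1
F3 | step 8 | 1-(benzyloxy)-4-(1,1-dimethoxyethyl)-2-methoxybenzene | COc1cc(C(C)(OC)OC)ccc1OCc1ccccc1
F4 | step 8 | tert-butyl{[(3R,4S)-4-(benzyloxy)-5-[4-(benzyloxy)phenyl]-3-({1-[4-(benzyloxy)-3-methoxyphenyl]-1-methoxyethyl}oxy)pentyl]oxy}dimethylsilane | CC(C)(C)[Si](C)(C)OCC[C@H]([C@@H](OCc1ccccc1)Cc1ccc(OCc2ccccc2)cc1)OC(C)(OC)c1ccc(OCc2ccccc2)c(OC)c1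
F0 | step 13 | none | none
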